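**Retrosynthetic overview**
1. The ester comes from selective acylation of the secondary allylic C6-OH of the daucenediol with phenol-protected 4-hydroxybenzoic acid.
2. The C4 carbinol comes from isopropyl-metal addition to a trans-fused hydroazulen-4-one, on the face opposite the angular methyl.
3. C5-H and C6-OH come from alpha-face epoxidation of a bicyclic dienone and SmI2 opening. The angular methyl steers both.
4. The seven-membered ring is formed second, by ring-closing metathesis at C7=C8. Its diene comes from the key C5–C6 bond, an intermolecular aldol addition of a regiodefined cyclopentanone enolate to acrolein.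
5. The five-membered ring is present from the start as 3-ethoxycyclopentenone. The C1 quaternary centre is set by copper-catalysed asymmetric conjugate addition of Me3Al.

Numbering: daucane numbering is used. C1 is the quaternary fusion carbon, C2 and C3 are ring CH2, C4 is the carbinol carbon bearing isopropyl, C5 is the fusion CH, C6 is the ester carbon, C7=C8(Me) is the alkene, and C9 and C10 are CH2. The beta face is the face of the angular methyl and alpha is the opposite face. The target is (1S,4R,5S,6S): trans-fused, 4-OH beta, H5 alpha, 6-O alpha.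

Assumption: the enantiomer of the chiral NHC ligand that gives the (S) quaternary carbon is used (about 90% ee expected), and the minor enantiomer is removed by recrystallising the diol obtained after desilylation.

**Step 1**
Reactants: 1 3-methylbut-3-en-1-ol
Product: 2 4-bromo-2-methylbut-1-ene
Conditions: CBr4, PPh3, CH2Cl2, 0 °C to rt
Reagents that add atoms: carbon tetrabromide, BrC(Br)(Br)Br
Why: Appel bromination converts the primary alcohol into the bromide by SN2 displacement of the oxyphosphonium ion under neutral conditions that leave the 1,1-disubstituted alkene untouched and create no stereocentre.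

**Step 2**
Reactants: 2 4-bromo-2-methylbut-1-ene; 3 3-ethoxycyclopent-2-en-1-one
Product: 6 3-(3-methylbut-3-en-1-yl)cyclopent-2-en-1-one, via Grignard reagent 4 (not isolated), via tertiary allylic alcohol 5 (not isolated)
Conditions: Mg, THF, 40 °C; then 3, 0 °C; then 1 M HCl, 0 °C to rt
Reagents that add atoms: none
Why: Stork–Danheiser alkylative carbonyl transposition, in which the Grignard reagent adds 1,2 to the vinylogous ester and mild acid ionises the adduct and expels ethanol to give the achiral beta-substituted enone.

**Step 3**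
Reactants: 6 3-(3-methylbut-3-en-1-yl)cyclopent-2-en-1-one
Product: 8 triethyl{[(3S)-3-methyl-3-(3-methylbut-3-en-1-yl)cyclopent-1-en-1-yl]oxy}silane, via aluminium enolate 7 (not isolated)
Conditions: Me3Al (3 equiv), Cu(OTf)2 (5 mol %), chiral 4,5-diphenylimidazolinium aryl-sulfonate (bidentate NHC precursor, 5 mol %, pre-treated with Ag2O), THF, −78 °C, 15 h; then TESOTf, −78 °C to rt
Reagents that add atoms: trimethylaluminium, C[Al](C)C; triethylsilyl trifluoromethanesulfonate, CC[Si](CC)(CC)OS(=O)(=O)C(F)(F)F
Why: Copper-catalysed asymmetric conjugate addition, in which the chiral NHC–copper methyl species attacks one enantiotopic face of the enone to set the quaternary C1 as (S) and O-silylation of the aluminium enolate locks the enolate regiochemistry at C4=C5.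

**Step 4**
Reactants: 8 triethyl{[(3S)-3-methyl-3-(3-methylbut-3-en-1-yl)cyclopent-1-en-1-yl]oxy}silane; 9 acrolein
Product: 11 (3S)-2-(1-hydroxyprop-2-en-1-yl)-3-methyl-3-(3-methylbut-3-en-1-yl)cyclopentan-1-one (mixture of diastereomers at C5 and C6), via lithium enolate 10 (not isolated)
Conditions: MeLi, THF, 0 °C to rt, 1 h; then 9, −78 °C, 15 min; AcOH quench at −78 °C
Reagents that add atoms: none
Why: Regiospecific lithium-enolate aldol addition, in which MeLi cleaves the silyl enol ether without enolate scrambling and the hindered C5 carbon adds 1,2 to the small reactive enal to join the two fragments through the C5–C6 bond, the uncontrolled C5 and C6 configurations being harmless because both are erased in step 6 and reset in steps 7 and 8.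

**Step 5**
Reactants: 11 aldol adduct
Product: 12 (3aS)-8-hydroxy-3a,6-dimethyl-3,3a,4,5,8,8a-hexahydroazulen-1(2H)-one (mixture at C5 and C6)
Conditions: second-generation Grubbs catalyst (5 mol %), CH2Cl2 (5 mM), reflux
Reagents that add atoms: none
Why: Ring-closing metathesis between the monosubstituted allylic-alcohol alkene and the 1,1-disubstituted alkene closes the seven-membered ring with loss of ethene, places the trisubstituted alkene unambiguously at C7=C8 and works for every diastereomer because cis- and trans-fused hydroazulenes are both unstrained.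

**Step 6**
Reactants: 12 bicyclic hydroxy ketone mixture
Product: 14 (3aS)-3a,6-dimethyl-3,3a,4,5-tetrahydroazulen-1(2H)-one, via allylic mesylate 13 (not isolated)
Conditions: MsCl, Et3N, CH2Cl2, 0 °C; then DBU, rt
Reagents that add atoms: none
Why: Mesylation followed by E1cB elimination of the beta-mesyloxy ketone funnels all diastereomers into one conjugated dienone in which C1 is the only stereocentre and the ring enforces the geometry of the new C5=C6 alkene.

**Step 7**
Reactants: 14 bicyclic dienone
Product: 15 (3aS,8S,8aR)-8,8a-epoxy-3a,6-dimethyl-3,3a,4,5,8,8a-hexahydroazulen-1(2H)-one (5alpha,6alpha-epoxide)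
Conditions: 30% aq H2O2, NaOH (0.3 equiv), MeOH, 0 °C
Reagents that add atoms: hydrogen peroxide, OO
Why: Weitz–Scheffer nucleophilic epoxidation, in which hydroperoxide adds to C6 rather than to the methyl-blocked C8 and the enolate closes on the alpha face because the beta face of C5 is shielded by the adjacent pseudo-axial angular methyl, which sets C6 as (S).

**Step 8**
Reactants: 15 alpha-epoxy ketone
Product: 17 (3aS,8S,8aS)-8-hydroxy-3a,6-dimethyl-3,3a,4,5,8,8a-hexahydroazulen-1(2H)-one, via samarium enolate 16 (not isolated)
Conditions: SmI2 (2.5 equiv), THF–MeOH, −90 °C, 10 min; pH 7 buffer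
Reagents that add atoms: none
Why: SmI2 reduction of an alpha,beta-epoxy ketone, in which two single-electron transfers cleave only the C5–O bond so that C6 keeps its configuration and methanol protonates the samarium enolate at −90 °C from the alpha face, opposite the angular methyl and next to the alpha-oriented C6 alkoxide, to give the trans ring fusion with C5 as (S).

**Step 9**
Reactants: 17 trans-fused hydroxy ketone
Product: 18 (3aS,8S,8aS)-3a,6-dimethyl-8-(triethylsilyloxy)-3,3a,4,5,8,8a-hexahydroazulen-1(2H)-one
Conditions: TESCl, imidazole, CH2Cl2, 0 °C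
Reagents that add atoms: chlorotriethylsilane, CC[Si](Cl)(CC)CC
Why: Standard silyl ether formation under weakly basic conditions masks the acidic C6 hydroxyl before the organometallic step without epimerising C5 or triggering beta-elimination.

**Step 10**
Reactants: 18 silyloxy ketone
Product: 19 (3R,3aS,4S,8aS)-6,8a-dimethyl-3-(propan-2-yl)-4-(triethylsilyloxy)-1,2,3,3a,4,7,8,8a-octahydroazulen-3-ol
Conditions: iPrMgCl (2 equiv), LaCl3·2LiCl (1 equiv), THF, −20 to 0 °C; H2O quench
Reagents that add atoms: isopropylmagnesium chloride, CC(C)[Mg]Cl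
Why: Lanthanide-promoted Grignard 1,2-addition, in which LaCl3·2LiCl activates the carbonyl and suppresses enolisation and hydride transfer while isopropyl attacks the cyclopentanone from the alpha face, anti to the pseudo-axial angular methyl and to the C5–C6 bond, so that the new hydroxyl is beta and C4 is (R).

**Step 11**
Reactants: 19 silyl-protected diol
Product: 20 (3R,3aS,4S,8aS)-6,8a-dimethyl-3-(propan-2-yl)-1,2,3,3a,4,7,8,8a-octahydroazulene-3,4-diol
Conditions: TBAF, AcOH, THF, 0 °C to rt; recrystallise
Reagents that add atoms: none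
Why: Fluoride-mediated desilylation buffered by acetic acid frees the C6 hydroxyl without ionising the allylic alcohol or touching the tertiary alcohol or any stereocentre.

**Step 12**
Reactants: 21 4-hydroxybenzoic acid
Product: 22 4-(pivaloyloxy)benzoic acid
Conditions: PivCl, aq NaOH, 0 °C; then HCl to pH 2
Reagents that add atoms: pivaloyl chloride, CC(C)(C)C(=O)Cl
Why: Schotten–Baumann acylation, in which the phenoxide is pivaloylated while any mixed anhydride formed at the carboxylate is hydrolysed in the aqueous base, giving the phenol-protected acid.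

**Step 13**
Reactants: 20 diol; 22 4-(pivaloyloxy)benzoic acid
Product: 24 [(3R,3aS,4S,8aS)-3-hydroxy-6,8a-dimethyl-3-(propan-2-yl)-1,2,3,3a,4,7,8,8a-octahydroazulen-4-yl] 4-(pivaloyloxy)benzoate, via O-acylisourea 23 (not isolated)
Conditions: DCC, DMAP (0.2 equiv), CH2Cl2, rt
Reagents that add atoms: none
Why: Steglich esterification, in which the acylpyridinium ion acylates only the secondary allylic C6 hydroxyl with retention because the C6–O bond is never broken and the tertiary C4 hydroxyl is too hindered to react.

**Step 14**
Reactants: 24 pivaloyl-protected ester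
Product: 25 [(3R,3aS,4S,8aS)-3-hydroxy-6,8a-dimethyl-3-(propan-2-yl)-1,2,3,3a,4,7,8,8a-octahydroazulen-4-yl] 4-hydroxybenzoate (target)
Conditions: ethylenediamine, CH2Cl2, rt
Reagents that add atoms: none
Why: Chemoselective aminolysis, in which the activated aryl pivalate is cleaved by the diamine far faster than the hindered secondary alkyl benzoate, releasing the free phenol without touching any stereocentre.

**Compound list**
1 | 3-methylbut-3-en-1-ol | C=C(C)CCO | starting material
2 | 4-bromo-2-methylbut-1-ene | C=C(C)CCBr | intermediate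
3 | 3-ethoxycyclopent-2-en-1-one | CCOC1=CC(=O)CC1 | starting material
4 | (3-methylbut-3-en-1-yl)magnesium bromide | C=C(C)CC[Mg]Br | intermediate
5 | 3-ethoxy-1-(3-methylbut-3-en-1-yl)cyclopent-2-en-1-ol (racemic) | CCOC1=CC(O)(CCC(C)=C)CC1 | intermediate
6 | 3-(3-methylbut-3-en-1-yl)cyclopent-2-en-1-one | O=C1C=C(CCC(C)=C)CC1 | intermediate
7 | dimethylaluminium C4=C5 enolate of (S)-3-methyl-3-(3-methylbut-3-en-1-yl)cyclopentanone | C[Al](C)OC1=C[C@@](C)(CCC(C)=C)CC1 | intermediate
8 | triethyl{[(3S)-3-methyl-3-(3-methylbut-3-en-1-yl)cyclopent-1-en-1-yl]oxy}silane | CC[Si](CC)(CC)OC1=C[C@@](C)(CCC(C)=C)CC1 | intermediate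
9 | acrolein (prop-2-enal) | C=CC=O | starting material
10 | lithium C4=C5 enolate of (S)-3-methyl-3-(3-methylbut-3-en-1-yl)cyclopentanone | [Li]OC1=C[C@@](C)(CCC(C)=C)CC1 | intermediate
11 | (3S)-2-(1-hydroxyprop-2-en-1-yl)-3-methyl-3-(3-methylbut-3-en-1-yl)cyclopentan-1-one, diastereomer mixture at C5 and C6 | C=CC(O)C1[C@@](C)(CCC(C)=C)CCC1=O | intermediate
12 | (3aS)-8-hydroxy-3a,6-dimethyl-3,3a,4,5,8,8a-hexahydroazulen-1(2H)-one, diastereomer mixture at C5 and C6 | CC1=CC(O)C2[C@@](C)(CC1)CCC2=O | intermediate
13 | methanesulfonate of 12 | CC1=CC(OS(C)(=O)=O)C2[C@@](C)(CC1)CCC2=O | intermediate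
14 | (3aS)-3a,6-dimethyl-3,3a,4,5-tetrahydroazulen-1(2H)-one | CC1=CC=C2[C@@](C)(CC1)CCC2=O | intermediate
15 | (3aS,8S,8aR)-8,8a-epoxy-3a,6-dimethyl-3,3a,4,5,8,8a-hexahydroazulen-1(2H)-one, epoxide anti to the angular methyl | CC1=C[C@@H]3O[C@]32[C@@](C)(CC1)CCC2=O | intermediate
16 | bis(diiodosamarium) C4=C5 enolate and C6 alkoxide from 15 | CC1=C[C@H](O[Sm](I)I)C=2[C@@](C)(CC1)CCC=2O[Sm](I)I | intermediate
17 | (3aS,8S,8aS)-8-hydroxy-3a,6-dimethyl-3,3a,4,5,8,8a-hexahydroazulen-1(2H)-one, trans-fused | CC1=C[C@H](O)[C@@H]2[C@@](C)(CC1)CCC2=O | intermediate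
18 | (3aS,8S,8aS)-3a,6-dimethyl-8-(triethylsilyloxy)-3,3a,4,5,8,8a-hexahydroazulen-1(2H)-one | CC1=C[C@H](O[Si](CC)(CC)CC)[C@@H]2[C@@](C)(CC1)CCC2=O | intermediate
19 | (3R,3aS,4S,8aS)-6,8a-dimethyl-3-(propan-2-yl)-4-(triethylsilyloxy)-1,2,3,3a,4,7,8,8a-octahydroazulen-3-ol | CC1=C[C@H](O[Si](CC)(CC)CC)[C@@H]2[C@@](C)(CC1)CC[C@@]2(O)C(C)C | intermediate
20 | (3R,3aS,4S,8aS)-6,8a-dimethyl-3-(propan-2-yl)-1,2,3,3a,4,7,8,8a-octahydroazulene-3,4-diol | CC1=C[C@H](O)[C@@H]2[C@@](C)(CC1)CC[C@@]2(O)C(C)C | intermediate
21 | 4-hydroxybenzoic acid | OC(=O)c1ccc(O)cc1 | starting material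
22 | 4-(pivaloyloxy)benzoic acid | CC(C)(C)C(=O)Oc1ccc(cc1)C(O)=O | intermediate
23 | O-acylisourea from 22 and DCC | CC(C)(C)C(=O)Oc1ccc(cc1)C(=O)OC(=NC1CCCCC1)NC1CCCCC1 | intermediate
24 | [(3R,3aS,4S,8aS)-3-hydroxy-6,8a-dimethyl-3-(propan-2-yl)-1,2,3,3a,4,7,8,8a-octahydroazulen-4-yl] 4-(pivaloyloxy)benzoate | CC1=C[C@H](OC(=O)c2ccc(OC(=O)C(C)(C)C)cc2)[C@@H]2[C@@](C)(CC1)CC[C@@]2(O)C(C)C | intermediate
25 | [(3R,3aS,4S,8aS)-3-hydroxy-6,8a-dimethyl-3-(propan-2-yl)-1,2,3,3a,4,7,8,8a-octahydroazulen-4-yl] 4-hydroxybenzoate | CC1=C[C@H](OC(=O)c2ccc(O)cc2)[C@@H]2[C@@](C)(CC1)CC[C@@]2(O)C(C)C | target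

Total step count: 14.
Longest linear sequence: 13 (steps 1 to 11, then 13 and 14).

**Steps most likely to fail**

**Step 3.** Five-membered enones give lower enantioselectivity than six-membered ones, and the aluminium enolate is sluggish towards silylation. The fallback forms the other bond to the quaternary carbon. It sets out from Grignard reagent 4 and comes back at 8. Reagent 4 is added to commercial 3-methylcyclopent-2-en-1-one (CC1=CC(=O)CC1) with Cu(OTf)2 and a chiral hydroxyalkyl-imidazolinium NHC precursor in Et2O at −30 °C. This gives the bromomagnesium enolate of (S)-3-methyl-3-(3-methylbut-3-en-1-yl)cyclopentanone F1. F1 is far more nucleophilic than 7 and is O-silylated with TESCl and Et3N to give 8.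

**Step 8.** Three things can go wrong: the beta-samarium alkoxide can be expelled to return dienone 14, the ketone can be over-reduced, or the proton can arrive on the wrong face. The fallback replaces the epoxide route by a carbon–boron route. It sets out from dienone 14 and comes back at 17, bypassing steps 7 and 8. Copper-catalysed conjugate borylation (CuCl, NaOtBu, Xantphos, B2pin2, MeOH, THF, rt) delivers boron to C6 from the alpha face, and methanol protonates the copper enolate on the same open face. This gives the 6alpha-pinacolboryl trans-fused ketone F2. Oxidation with NaBO3·4H2O in THF–H2O proceeds with retention and gives 17.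

**Step 10.** A branched Grignard reagent on a hindered, enolisable beta-silyloxy ketone may enolise, reduce or eliminate instead of adding. The fallback uses a slimmer sp2 nucleophile that has no transferable hydride. It sets out from 18 and comes back at 19. Isopropenylmagnesium bromide with CeCl3 in THF at −78 °C adds from the same alpha face and gives the isopropenyl carbinol F3. Its 1,1-disubstituted alkene is then hydrogenated selectively with H2 and RhCl(PPh3)3 in benzene, conditions under which the hindered trisubstituted ring alkene is inert, and this gives 19.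

**Further compounds**
F1 | step 3 | bromomagnesium C4=C5 enolate of (S)-3-methyl-3-(3-methylbut-3-en-1-yl)cyclopentanone | Br[Mg]OC1=C[C@@](C)(CCC(C)=C)CC1
F2 | step 8 | (3aS,8S,8aR)-3a,6-dimethyl-8-(4,4,5,5-tetramethyl-1,3,2-dioxaborolan-2-yl)-3,3a,4,5,8,8a-hexahydroazulen-1(2H)-one | CC1=C[C@H](B3OC(C)(C)C(C)(C)O3)[C@@H]2[C@@](C)(CC1)CCC2=O
F3 | step 10 | (3S,3aS,4S,8aS)-6,8a-dimethyl-3-(prop-1-en-2-yl)-4-(triethylsilyloxy)-1,2,3,3a,4,7,8,8a-octahydroazulen-3-ol | CC1=C[C@H](O[Si](CC)(CC)CC)[C@@H]2[C@@](C)(CC1)CC[C@@]2(O)C(C)=C
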